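## Analysis of the target

Target 33 is a manumycin-type epoxyquinol. Its core, ring A, is a cyclohex-2-enone (C1 ketone, C2=C3) whose C5–C6 bond carries an epoxide. C2 bears the nitrogen of a (2E,4E,6R)-4,6-dimethyldeca-2,4-dienamide, and the tertiary carbinol C4 bears an all-E triene ending in the amide of 2-amino-3-hydroxycyclopent-2-enone (ring B, a vinylogous acid). There are four stereocentres: C4 (S), C5 (R) and C6 (S) are contiguous on ring A, with the C4 hydroxyl on the same face as the epoxide oxygen, and the fourth, C6 of the upper acyl chain (R), is remote and must come in with its own fragment. The epoxy ketone is open to bases and nucleophiles, the doubly allylic tertiary alcohol ionises and aromatises under acid, both polyene amides are sensitive to light, acid and radicals, and ring B is acidic; the chains should therefore arrive late and under near-neutral conditions. The hard part is the syn relationship on ring A combined with absolute control at C4, a quaternary centre whose two ring arms differ only at a distance; intermolecular oxidation of a quinol gives no handle on either. The strategy rests on the hidden mirror plane of ring A through C1 and C4: C2 and C6 are both α, and C3 and C5 both β, to the C1 ketone. A symmetric 2,6-dibromo-4-hydroxydienone therefore maps onto the ring, with the C5 oxygen reachable from the C4 oxygen over a one-atom bridge, the C6 bromide as leaving group for the epoxide and the C2 bromide as handle for the amide nitrogen.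

## Retrosynthetic reasoning

Target 33 is first cut at the single bond between the second and third carbon of the triene (counted from ring A), giving vinylstannane 32 and bromodienamide 29. This is an sp2–sp2 bond between two alkenes whose E geometry can be fixed beforehand in each half, and a Stille coupling makes it at room temperature without base. The cut keeps the acidic ring B and most of the light-sensitive triene out of every earlier step. The forward reaction must retain both alkene geometries and tolerate the free enol, the tertiary alcohol and the epoxy ketone.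

The C–Sn bond of 32 is traced to terminal alkyne 31 (syn hydrostannation), and 31 to its silyl-capped form 30. A two-carbon alkyne on C4 is the least demanding way to carry the first two triene carbons through the ring chemistry: it is linear and does not crowd C4, it is inert to base and conjugate addition, and its bulky silyl cap keeps it away from copper. The forward reactions must place tin on the terminal carbon and leave the enone and epoxide alone.

The C2–N bond of 30 is cut next, giving bromo epoxide 9 and primary dienamide 20. The C2 bromide is what remains of the symmetric precursor, so the nitrogen needs no separate introduction, and a copper-catalysed vinyl amidation makes the enamide without passing through a free 2-amino enone. It is placed before desilylation because a terminal alkyne would not survive copper.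

The C6–O bond of the epoxide in 9 is opened to bromohydrin 8, the boron-free form of boronate 7. Closing the epoxide by displacement of bromide fixes its face: the C5 oxygen is already in place and attacks C6 from its own side, so the epoxide oxygen ends up syn to the C4 hydroxyl. Because C6 is α to the ketone it can epimerise, and only the epimer with bromide anti to oxygen can close, so the configuration of C6 in 7 need not be perfect.

The C5–O bond of 7 is the key disconnection. Cutting it, together with the two B–O bonds, leads to the achiral dibromoquinol 4 and phenylboronic acid 5 by way of boronic hemiester 6. This is the place to cut because it is the one bond whose formation turns the mirror-symmetric dienone into a chiral ring. One conjugate addition creates C5, makes C4 a stereocentre and generates C6, and a tether from the C4 oxygen guarantees the syn relationship. The forward reaction must distinguish the two enantiotopic bromoenone arms, which is asked of a chiral amine–thiourea catalyst, and must stop after one addition.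

Quinol 4 is cut at the C4–alkyne bond into 2,6-dibromo-1,4-benzoquinone 1 and silylacetylene 2, used as its lithium acetylide 3. Quinone 1 already has the C1 oxygen and both bromides, and its two carbonyls differ sharply in hindrance, so one 1,2-addition at the open carbonyl gives the key-step precursor in a single step.

Dienamide 20 is cut at C2=C3 into enal 18 and phosphonate 19 (Horner–Wadsworth–Emmons), and 18 at its trisubstituted alkene into aldehyde 16 and formyl ylide 17 (Wittig). Both olefinations favour the E isomer and neither needs a strong base near the stereocentre. Aldehyde 16 comes from alcohol 15, and its stereocentre from the auxiliary-controlled methylation that turns acyl oxazolidinone 12 into 14 via enolate 13; 12 is made from oxazolidinone 10 and hexanoyl chloride 11.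

Bromodienamide 29 is cut at its amide bond into acid 24 (activated as acid chloride 28) and the aminocyclopentenone salt 27. Acid 24 is traced through aldehyde 23 to dienolate 22, the ring-opened form of the pyridine complex 21, which supplies a five-carbon chain with both alkenes already trans. Salt 27 comes from cyclopentane-1,3-dione 25 by nitration to 26 and hydrogenation.

## Alternatives that were turned down

Alternative 1: The C4–O and C5–O bonds are traced to the ipso and ortho carbons of benzoic acid A1, the carboxyl carbon being kept as the future first carbon of the triene. In the forward direction, whole cells that express benzoate 1,2-dioxygenase but lack the diol dehydrogenase add both oxygen atoms of dioxygen to one face of A1 and give the cis-diol acid A2.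
- For: one step from the simplest arene sets C4 and C5 with the right relative and absolute configuration, and an active site that binds a flat arene in one orientation leaves little room for the other enantiomer. On this point it is stronger than the chosen route, whose enantioselectivity depends on an untested catalyst–substrate match.
- Against: A2 has no oxygen at C1 or C6 and no nitrogen at C2, so three heteroatoms must still be placed regioselectively on a diene that rearomatises readily by dehydration and decarboxylation. The carboxyl group must be reduced and olefinated next to a tertiary alcohol, and the two hydroxyls must be told apart so that only the C5 oxygen becomes the epoxide. A blocked mutant strain is also needed.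
- Comparison: the chosen strategy gives up the enzyme's certainty but delivers, in the step that creates chirality, the whole substitution pattern of ring A: the C1 ketone, a leaving group at C6 and a coupling handle at C2.

Alternative 2: Ring A is opened at C2=C3 to the acyclic cis-epoxy vinyl ketone A3, whose C4 carries two vinyl groups and is not yet a stereocentre. In the forward direction the second-generation Hoveyda–Grubbs catalyst joins one of the two vinyl groups to the vinyl ketone by ring-closing metathesis, forming the enone of A4 and leaving the other vinyl group as the first two carbons of the triene.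
- For: ring-closing metathesis to a six-membered enone is a more dependable bond-forming event than the key step chosen here, and the remaining vinyl group is a ready handle.
- Against: the key step creates no stereocentre from an achiral precursor. C5 and C6 must already be present in A3 as an enantioenriched cis-epoxide, made by a separate asymmetric epoxidation on the substrate class (cis-disubstituted alkenes) where such reactions are weakest. The configuration of C4 then depends on which diastereotopic vinyl group cyclises; both give the same ring size, so the syn relationship is only a conformational preference, not a mechanistic necessity. A3 combines a polymerisable vinyl ketone, an epoxide and a bis-allylic tertiary alcohol and would take many steps to assemble. A4 has no substituent at C2, so halogenation and amidation must follow, and growing a vinyl group into an all-E triene is less geometry-safe than a Stille coupling of preformed E-alkenes.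
- Comparison: the chosen route reaches its key-step precursor in one step, enforces syn delivery through a cis-fused ring, and leaves the key step with the C2 handle in place.

Alternative 3: The C4 oxygen and the epoxide oxygen are traced to the two atoms of one molecule of singlet oxygen: the syn-bis-epoxide A7 is the rearranged form of endoperoxide A6, which comes from the silyloxy diene A5. In the forward direction singlet oxygen adds across the diene termini C3 and C6 of A5 on the face opposite the silyloxy group and gives A6. O–O homolysis then collapses A6 to A7, and later oxidation at C1 and β-elimination open the C3–C4 epoxide to the enone and the C4 hydroxyl.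
- For: both oxygens arrive on one face in a single pericyclic step, so the syn relationship is built in as firmly as by the tether, and the reagent is cheap and traceless.
- Against: the absolute configuration must come from the single stereocentre of A5, which has to be made enantioenriched and aromatises readily by 1,4-elimination. Facial control by one allylic substituent on a nearly flat diene is not secure. The rearrangement of A6 competes with Kornblum–DeLaMare fragmentation. After A7 there remain desilylation, oxidation, regioselective epoxide opening and, again, introduction of the C2 nitrogen on an unsubstituted enone.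
- Comparison: it is clearly longer and spends a pre-made stereocentre to control three others, where the chosen route makes all three from an achiral compound with a catalyst.

Key step: step 2

## Remarks on the chemistry

- The silyl cap on the alkyne is triisopropylsilyl, chosen so that the alkyne survives carbonate base and copper in step 16.
- The sense of induction of the quinine-derived catalyst in step 2 is assumed to be the one drawn; if it proves opposite, the pseudo-enantiomeric quinidine-derived catalyst is used.
- Ring B is written as its enol tautomer throughout.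

## Route

Step 1
Reactants: 1 2,6-dibromo-1,4-benzoquinone; 2 ethynyltriisopropylsilane
Product: 4 2,6-dibromo-4-hydroxy-4-[(triisopropylsilyl)ethynyl]cyclohexa-2,5-dien-1-one, via lithium (triisopropylsilyl)acetylide 3 (not isolated)
Conditions: 2, n-BuLi, THF, −78 °C; then added to 1, THF, −78 °C; AcOH quench at −78 °C
Reagents that add atoms: none
Why: 1,2-Addition of a lithium acetylide to a quinone carbonyl; the carbonyl flanked by the two C–Br bonds is shielded, so the acetylide should add at the open C4 carbonyl and give the symmetric quinol, which has no stereocentre.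

Step 2
Reactants: 4 2,6-dibromo-4-hydroxy-4-[(triisopropylsilyl)ethynyl]cyclohexa-2,5-dien-1-one; 5 phenylboronic acid
Product: 7 (3aS,4R,7aR)-4,6-dibromo-2-phenyl-7a-[(triisopropylsilyl)ethynyl]-3a,7a-dihydro-1,3,2-benzodioxaborol-5(4H)-one, via boronic hemiester 6 (not isolated)
Conditions: 5 (1.2 equiv), quinine-derived amine–thiourea [9-amino-9-deoxy-epi-quinine 3,5-bis(trifluoromethyl)phenyl thiourea] (10 mol%), 4 Å molecular sieves, toluene, 0 °C → rt
Reagents that add atoms: none
Why: Proposed new method: the C4 hydroxyl of 4 condenses with 5 to the boronic hemiester 6, the quinuclidine nitrogen of the catalyst activates the remaining B–OH (as a general base or through a B–N ate complex) while the thiourea hydrogen-bonds the C1 carbonyl, and the boron-bound oxygen adds to C5 of one bromoenone, after which the bromo enolate is protonated at C6. The closest known reaction type is the amine–thiourea-catalysed oxa-Michael addition of boronic hemiesters of γ-hydroxy enones, and hemiacetal-tethered oxa-Michael desymmetrisations of para-quinols show that the dienone class accepts oxygen delivered from C4; what is new is boron as the tether on a dienone and the 2,6-dibromo substitution. The 1,3,2-dioxaborolane ring closes 5-exo-trig. C5 is controlled by the tether, because a five-membered ring fused to the cyclohexenone can only be cis, which puts C5–O syn to C4–O. C4 becomes a stereocentre through the choice between the two enantiotopic bromoenone arms, and this choice is controlled by the chiral catalyst, which holds the hemiester over one arm. C6 is set on protonation and stays epimerisable through the enol; the bromide should settle anti to the C5 oxygen, and any syn epimer is corrected in step 3, where only the anti epimer can close. The step needs enantiotopic-group selectivity and mono-addition; the second is secured by the substrate, since boron has no free hydroxyl left once the ring is closed, and the α-bromine makes C5 electrophilic enough for mild activation at low temperature, where the uncatalysed and the reverse reaction should stay slow.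

Step 3
Reactants: 7 (3aS,4R,7aR)-4,6-dibromo-2-phenyl-7a-[(triisopropylsilyl)ethynyl]-3a,7a-dihydro-1,3,2-benzodioxaborol-5(4H)-one
Product: 9 (1S,5R,6R)-3-bromo-5-hydroxy-5-[(triisopropylsilyl)ethynyl]-7-oxabicyclo[4.1.0]hept-3-en-2-one, via bromohydrin diol 8 (not isolated)
Conditions: pinacol (3 equiv), MeCN, rt; then K2CO3, 0 °C → rt
Reagents that add atoms: none
Why: Transesterification moves boron onto the tetrasubstituted diol, and the freed C5 alkoxide displaces the anti C6 bromide (intramolecular SN2, 3-exo-tet) with inversion, so the epoxide oxygen stays on the face of the C4 hydroxyl; the irreversible closure pulls the boron exchange forward, and the syn C4 alkoxide cannot reach the rear of C5, so no Payne migration is expected.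

Step 4
Reactants: 10 (R)-4-benzyl-1,3-oxazolidin-2-one; 11 hexanoyl chloride
Product: 12 (R)-4-benzyl-3-hexanoyl-1,3-oxazolidin-2-one
Conditions: Et3N, DMAP (cat.), CH2Cl2, 0 °C → rt
Reagents that add atoms: none
Why: N-Acylation of the oxazolidinone through the acylpyridinium ion; the standard attachment of an Evans auxiliary.

Step 5
Reactants: 12 (R)-4-benzyl-3-hexanoyl-1,3-oxazolidin-2-one
Product: 14 (R)-4-benzyl-3-[(R)-2-methylhexanoyl]-1,3-oxazolidin-2-one, via sodium Z-enolate 13 (not isolated)
Conditions: NaN(SiMe3)2, THF, −78 °C; then MeI, −78 °C
Reagents that add atoms: iodomethane, CI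
Why: Evans alkylation: the chelated Z-enolate is methylated on the face away from the benzyl group, which for the (R)-auxiliary should give the (R)-2-methyl centre; the minor diastereomer is removed by chromatography.

Step 6
Reactants: 14 (R)-4-benzyl-3-[(R)-2-methylhexanoyl]-1,3-oxazolidin-2-one
Product: 15 (R)-2-methylhexan-1-ol
Conditions: LiBH4, MeOH (1 equiv), THF, 0 °C
Reagents that add atoms: none
Why: Reductive cleavage of the imide at the exocyclic carbonyl; no enolate is formed, so the stereocentre is kept, and the auxiliary is recovered.

Step 7
Reactants: 15 (R)-2-methylhexan-1-ol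
Product: 16 (R)-2-methylhexanal
Conditions: Dess–Martin periodinane, CH2Cl2, 0 °C → rt; used at once as a crude solution
Reagents that add atoms: none
Why: Dess–Martin oxidation under near-neutral conditions should not epimerise the α-centre; the volatile aldehyde is not stored.

Step 8
Reactants: 16 (R)-2-methylhexanal; 17 2-(triphenylphosphoranylidene)propanal
Product: 18 (2E,4R)-2,4-dimethyloct-2-enal
Conditions: toluene, 90 °C
Reagents that add atoms: none
Why: Wittig reaction of a stabilised formyl ylide, base-free and E-selective for the trisubstituted enal; the conjugated product is less reactive toward the ylide than the aliphatic aldehyde.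

Step 9
Reactants: 18 (2E,4R)-2,4-dimethyloct-2-enal; 19 diethyl (2-amino-2-oxoethyl)phosphonate
Product: 20 (2E,4E,6R)-4,6-dimethyldeca-2,4-dienamide
Conditions: LiCl, DBU, MeCN, 0 °C → rt
Reagents that add atoms: none
Why: Horner–Wadsworth–Emmons olefination under Masamune–Roush conditions should give the E-alkene and the primary amide in one step; the mild amine base avoids γ-deprotonation of the enal and so protects the C6 centre.

Step 10
Reactants: 21 pyridine–sulfur trioxide complex (pyridinium-1-sulfonate)
Product: 22 potassium (1E,3E)-5-oxopenta-1,3-dien-1-olate (glutaconaldehyde potassium salt)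
Conditions: KOH, H2O, −20 °C → 40 °C
Reagents that add atoms: potassium hydroxide, [K+].[OH-]
Why: Zincke-type ring opening: hydroxide adds at C2 of the N-sulfonylpyridinium ion, the ring opens and hydrolysis releases sulfamate and the all-trans dienolate, which crystallises.

Step 11
Reactants: 22 potassium (1E,3E)-5-oxopenta-1,3-dien-1-olate
Product: 23 (2E,4E)-5-bromopenta-2,4-dienal
Conditions: PPh3, Br2, CH2Cl2, 0 °C; then 22, 0 °C → rt
Reagents that add atoms: bromine, BrBr
Why: The enolate oxygen is activated as an oxyphosphonium ion by Ph3PBr2 and replaced by bromide through addition–elimination (formation of a vinylogous acid bromide); the E,E-dienal is the thermodynamic product.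

Step 12
Reactants: 23 (2E,4E)-5-bromopenta-2,4-dienal
Product: 24 (2E,4E)-5-bromopenta-2,4-dienoic acid
Conditions: NaClO2, NaH2PO4, 2-methylbut-2-ene, t-BuOH/H2O, 0 °C → rt
Reagents that add atoms: sodium chlorite, [Na+].[O-]Cl=O
Why: Pinnick oxidation of an enal to the acid; the scavenger removes hypochlorite, so the bromodiene is not touched.

Step 13
Reactants: 25 cyclopentane-1,3-dione
Product: 26 2-nitrocyclopentane-1,3-dione (enol form)
Conditions: fuming HNO3, Et2O, 0 °C → rt
Reagents that add atoms: nitric acid, O[N+](=O)[O-]
Why: Electrophilic nitration of the enol at C2, the only nucleophilic carbon of the dione.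

Step 14
Reactants: 26 2-nitrocyclopentane-1,3-dione (enol form)
Product: 27 2-amino-3-hydroxycyclopent-2-en-1-one hydrochloride
Conditions: H2 (1 atm), Pd/C, HCl, MeOH, rt
Reagents that add atoms: hydrogen chloride, Cl
Why: Catalytic hydrogenation of the nitro group; the amine is trapped as its hydrochloride, which prevents self-condensation of the α-amino ketone.

Step 15
Reactants: 24 (2E,4E)-5-bromopenta-2,4-dienoic acid; 27 2-amino-3-hydroxycyclopent-2-en-1-one hydrochloride
Product: 29 (2E,4E)-5-bromo-N-(2-hydroxy-5-oxocyclopent-1-en-1-yl)penta-2,4-dienamide, via acid chloride 28 (not isolated)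
Conditions: (COCl)2, DMF (cat.), CH2Cl2, 0 °C → rt; then 27, Et3N, THF, 0 °C → rt
Reagents that add atoms: none
Why: Acid chloride formation and N-acylation of the liberated amine; any enol ester formed first should pass its acyl group to nitrogen, the more nucleophilic and thermodynamically preferred site.

Step 16
Reactants: 9 (1S,5R,6R)-3-bromo-5-hydroxy-5-[(triisopropylsilyl)ethynyl]-7-oxabicyclo[4.1.0]hept-3-en-2-one; 20 (2E,4E,6R)-4,6-dimethyldeca-2,4-dienamide
Product: 30 (2E,4E,6R)-N-[(1S,5R,6R)-5-hydroxy-2-oxo-5-[(triisopropylsilyl)ethynyl]-7-oxabicyclo[4.1.0]hept-3-en-3-yl]-4,6-dimethyldeca-2,4-dienamide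
Conditions: CuI (10 mol%), 3,4,7,8-tetramethyl-1,10-phenanthroline (20 mol%), K2CO3, toluene, 60 °C
Reagents that add atoms: none
Why: Goldberg-type copper-catalysed amidation of a vinyl bromide: the monovalent copper amidate inserts into the activated C2–Br bond of the α-bromo enone and reductive elimination forms the enamide; a phenanthroline ligand is chosen because it cannot add to the enone, and the bulky silyl group keeps the alkyne from copper.

Step 17
Reactants: 30 (2E,4E,6R)-N-[(1S,5R,6R)-5-hydroxy-2-oxo-5-[(triisopropylsilyl)ethynyl]-7-oxabicyclo[4.1.0]hept-3-en-3-yl]-4,6-dimethyldeca-2,4-dienamide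
Product: 31 (2E,4E,6R)-N-[(1S,5R,6R)-5-ethynyl-5-hydroxy-2-oxo-7-oxabicyclo[4.1.0]hept-3-en-3-yl]-4,6-dimethyldeca-2,4-dienamide
Conditions: Bu4NF, AcOH, THF, 0 °C → rt
Reagents that add atoms: none
Why: Fluoride-induced protodesilylation of an alkynylsilane; buffering with acetic acid keeps the medium from becoming basic enough to harm the epoxy ketone.

Step 18
Reactants: 31 (2E,4E,6R)-N-[(1S,5R,6R)-5-ethynyl-5-hydroxy-2-oxo-7-oxabicyclo[4.1.0]hept-3-en-3-yl]-4,6-dimethyldeca-2,4-dienamide
Product: 32 (2E,4E,6R)-N-[(1S,5R,6R)-5-hydroxy-2-oxo-5-[(E)-2-(tributylstannyl)ethenyl]-7-oxabicyclo[4.1.0]hept-3-en-3-yl]-4,6-dimethyldeca-2,4-dienamide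
Conditions: Bu3SnH (slow addition), PdCl2(PPh3)2 (3 mol%), THF, 0 °C
Reagents that add atoms: tributyltin hydride, CCCC[SnH](CCCC)CCCC
Why: Palladium-catalysed hydrostannation of a terminal alkyne is a syn addition, and the fully substituted C4 should direct tin to the terminal carbon, giving the E-vinylstannane; the alkyne reacts much faster than the captodative enone.

Step 19
Reactants: 32 (2E,4E,6R)-N-[(1S,5R,6R)-5-hydroxy-2-oxo-5-[(E)-2-(tributylstannyl)ethenyl]-7-oxabicyclo[4.1.0]hept-3-en-3-yl]-4,6-dimethyldeca-2,4-dienamide; 29 (2E,4E)-5-bromo-N-(2-hydroxy-5-oxocyclopent-1-en-1-yl)penta-2,4-dienamide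
Product: 33 (2E,4E,6R)-N-[(1S,5S,6R)-5-hydroxy-5-[(1E,3E,5E)-7-[(2-hydroxy-5-oxocyclopent-1-en-1-yl)amino]-7-oxohepta-1,3,5-trien-1-yl]-2-oxo-7-oxabicyclo[4.1.0]hept-3-en-3-yl]-4,6-dimethyldeca-2,4-dienamide
Conditions: PdCl2(MeCN)2 (5 mol%), DMF, rt, dark
Reagents that add atoms: none
Why: Stille coupling of a vinylstannane with a dienyl bromide under ligand-free, base-free conditions (the divalent palladium salt is reduced in the flask to zerovalent palladium); both partners couple with retention, so the all-E triene should result, and no ring A stereocentre is touched.

## Compound list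

1 | 2,6-dibromo-1,4-benzoquinone | O=C1C=C(Br)C(=O)C(Br)=C1 | starting material
2 | ethynyltriisopropylsilane | C#C[Si](C(C)C)(C(C)C)C(C)C | starting material
3 | lithium (triisopropylsilyl)acetylide | [Li+].[C-]#C[Si](C(C)C)(C(C)C)C(C)C | intermediate (not isolated)
4 | 2,6-dibromo-4-hydroxy-4-[(triisopropylsilyl)ethynyl]cyclohexa-2,5-dien-1-one | O=C1C(Br)=CC(O)(C#C[Si](C(C)C)(C(C)C)C(C)C)C=C1Br | intermediate
5 | phenylboronic acid | OB(O)c1ccccc1 | starting material
6 | 3,5-dibromo-4-oxo-1-[(triisopropylsilyl)ethynyl]cyclohexa-2,5-dien-1-yl hydrogen phenylboronate | O=C1C(Br)=CC(OB(O)c2ccccc2)(C#C[Si](C(C)C)(C(C)C)C(C)C)C=C1Br | intermediate (not isolated)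
7 | (3aS,4R,7aR)-4,6-dibromo-2-phenyl-7a-[(triisopropylsilyl)ethynyl]-3a,7a-dihydro-1,3,2-benzodioxaborol-5(4H)-one (cis-fused boronate over the C4 and C5 oxygens, C6 bromide anti to the C5 oxygen) | BrC1=C[C@@](OB(c3ccccc3)O2)(C#C[Si](C(C)C)(C(C)C)C(C)C)[C@H]2[C@@H](Br)C1=O | intermediate
8 | (4R,5S,6R)-2,6-dibromo-4,5-dihydroxy-4-[(triisopropylsilyl)ethynyl]cyclohex-2-en-1-one | BrC1=C[C@@](O)(C#C[Si](C(C)C)(C(C)C)C(C)C)[C@H](O)[C@@H](Br)C1=O | intermediate (not isolated)
9 | (1S,5R,6R)-3-bromo-5-hydroxy-5-[(triisopropylsilyl)ethynyl]-7-oxabicyclo[4.1.0]hept-3-en-2-one | BrC1=C[C@@](O)(C#C[Si](C(C)C)(C(C)C)C(C)C)[C@@H]2O[C@@H]2C1=O | intermediate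
10 | (R)-4-benzyl-1,3-oxazolidin-2-one | O=C1N[C@H](Cc2ccccc2)CO1 | starting material
11 | hexanoyl chloride | CCCCCC(Cl)=O | starting material
12 | (R)-4-benzyl-3-hexanoyl-1,3-oxazolidin-2-one | CCCCCC(=O)N1[C@H](Cc2ccccc2)COC1=O | intermediate
13 | sodium (Z)-1-[(R)-4-benzyl-2-oxo-1,3-oxazolidin-3-yl]hex-1-en-1-olate | [Na+].CCCC/C=C(\[O-])N1[C@H](Cc2ccccc2)COC1=O | intermediate (not isolated)
14 | (R)-4-benzyl-3-[(R)-2-methylhexanoyl]-1,3-oxazolidin-2-one | CCCC[C@@H](C)C(=O)N1[C@H](Cc2ccccc2)COC1=O | intermediate
15 | (R)-2-methylhexan-1-ol | CCCC[C@@H](C)CO | intermediate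
16 | (R)-2-methylhexanal | CCCC[C@@H](C)C=O | intermediate
17 | 2-(triphenylphosphoranylidene)propanal | CC(C=O)=P(c1ccccc1)(c1ccccc1)c1ccccc1 | starting material
18 | (2E,4R)-2,4-dimethyloct-2-enal | CCCC[C@@H](C)/C=C(\C)C=O | intermediate
19 | diethyl (2-amino-2-oxoethyl)phosphonate | CCOP(=O)(CC(N)=O)OCC | starting material
20 | (2E,4E,6R)-4,6-dimethyldeca-2,4-dienamide | CCCC[C@@H](C)/C=C(C)/C=C/C(N)=O | intermediate
21 | pyridine–sulfur trioxide complex (pyridinium-1-sulfonate) | [O-]S(=O)(=O)[n+]1ccccc1 | starting material
22 | potassium (1E,3E)-5-oxopenta-1,3-dien-1-olate | [K+].[O-]/C=C/C=C/C=O | intermediate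
23 | (2E,4E)-5-bromopenta-2,4-dienal | Br/C=C/C=C/C=O | intermediate
24 | (2E,4E)-5-bromopenta-2,4-dienoic acid | Br/C=C/C=C/C(O)=O | intermediate
25 | cyclopentane-1,3-dione | O=C1CCC(=O)C1 | starting material
26 | 2-nitrocyclopentane-1,3-dione, enol form (3-hydroxy-2-nitrocyclopent-2-en-1-one) | O=C1CCC(O)=C1[N+](=O)[O-] | intermediate
27 | 2-amino-3-hydroxycyclopent-2-en-1-one hydrochloride | Cl.NC1=C(O)CCC1=O | intermediate
28 | (2E,4E)-5-bromopenta-2,4-dienoyl chloride | Br/C=C/C=C/C(Cl)=O | intermediate (not isolated)
29 | (2E,4E)-5-bromo-N-(2-hydroxy-5-oxocyclopent-1-en-1-yl)penta-2,4-dienamide | Br/C=C/C=C/C(=O)NC1=C(O)CCC1=O | intermediate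
30 | (2E,4E,6R)-N-[(1S,5R,6R)-5-hydroxy-2-oxo-5-[(triisopropylsilyl)ethynyl]-7-oxabicyclo[4.1.0]hept-3-en-3-yl]-4,6-dimethyldeca-2,4-dienamide | CCCC[C@@H](C)/C=C(C)/C=C/C(=O)NC1=C[C@@](O)(C#C[Si](C(C)C)(C(C)C)C(C)C)[C@@H]2O[C@@H]2C1=O | intermediate
31 | (2E,4E,6R)-N-[(1S,5R,6R)-5-ethynyl-5-hydroxy-2-oxo-7-oxabicyclo[4.1.0]hept-3-en-3-yl]-4,6-dimethyldeca-2,4-dienamide | CCCC[C@@H](C)/C=C(C)/C=C/C(=O)NC1=C[C@@](O)(C#C)[C@@H]2O[C@@H]2C1=O | intermediate
32 | (2E,4E,6R)-N-[(1S,5R,6R)-5-hydroxy-2-oxo-5-[(E)-2-(tributylstannyl)ethenyl]-7-oxabicyclo[4.1.0]hept-3-en-3-yl]-4,6-dimethyldeca-2,4-dienamide | CCCC[C@@H](C)/C=C(C)/C=C/C(=O)NC1=C[C@@](O)(/C=C/[Sn](CCCC)(CCCC)CCCC)[C@@H]2O[C@@H]2C1=O | intermediate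
33 | (2E,4E,6R)-N-[(1S,5S,6R)-5-hydroxy-5-[(1E,3E,5E)-7-[(2-hydroxy-5-oxocyclopent-1-en-1-yl)amino]-7-oxohepta-1,3,5-trien-1-yl]-2-oxo-7-oxabicyclo[4.1.0]hept-3-en-3-yl]-4,6-dimethyldeca-2,4-dienamide | CCCC[C@@H](C)/C=C(C)/C=C/C(=O)NC1=C[C@@](O)(/C=C/C=C/C=C/C(=O)NC2=C(O)CCC2=O)[C@@H]2O[C@@H]2C1=O | target

## Step count and least certain steps

Total step count: 19 steps. Longest linear sequence: 10 steps (steps 4 to 9, then 16 to 19). The ring A line itself takes 7 steps from 1 (steps 1 to 3 and 16 to 19).

**Step 2 (key step, proposed new method).** Four processes may defeat it. The catalyst may discriminate poorly between the two enantiotopic bromoenone arms, because it must read a difference that lies on the far side of boron. An uncatalysed or merely base-catalysed closure of hemiester 6 may run beside the catalysed one and dilute the enantiomeric excess. The addition may reverse (E1cB return from the bromo enolate to 6), which would let the enantiomers equilibrate with time. Dehydrobromination across C5–C6 may follow the addition. Fallback with known chemistry, setting out from 4: the tether atom is changed from boron to carbon. An acetalisation/oxa-Michael cascade of the quinol with 2-methylpropanal under a chiral BINOL-derived phosphoric acid, an established way to desymmetrise para-quinols, should give the cis-fused 1,3-dioxolane F1. Acid-catalysed methanolysis (TsOH, MeOH) then frees bromohydrin diol 8, which is closed with K2CO3 as in the second half of step 3, so that the route is rejoined at 9. The price is one more step and an acidic deprotection next to the tertiary alcohol.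

**Step 16.** Turnover at a hindered, electron-poor vinyl bromide may be slow, leaving the carbonate base time to attack the epoxy ketone by enolisation, retro-aldol cleavage or opening by the amidate; catalyst poisoning by chelation of copper between the C1 carbonyl and the new amide is also possible. Fallback, setting out from 9: the C2–N bond is made with an ammonia surrogate and the amide bond by acylation. Coupling with benzophenone imine (Pd2(dba)3, Xantphos, Cs2CO3, dioxane, 50 °C; a zerovalent palladium cycle) should give the N-(diphenylmethylidene)amino enone F2, and aqueous citric acid frees the 2-amino enone F3. Enal 18 is converted by a Horner–Wadsworth–Emmons reaction with diethylphosphonoacetic acid (two equivalents of base) into (2E,4E,6R)-4,6-dimethyldeca-2,4-dienoic acid F4, and (COCl)2 gives the dienoyl chloride F5. Acylation of F3 with F5 in the presence of pyridine returns to the route at 30.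

**Step 18.** Tin may be delivered to the internal alkyne carbon, or the palladium hydride may transfer hydride to the enone or the epoxy ketone instead of the alkyne. Fallback, setting out from 31 and 29: the order of bond formation is reversed. Sonogashira coupling (PdCl2(PPh3)2, CuI, iPr2NH, THF, rt) should give the dienyne F6. Ruthenium-catalysed trans-hydrosilylation ((EtO)3SiH, [Cp*Ru(MeCN)3]PF6, CH2Cl2, 0 °C) gives the vinylsilane F7; silicon on either alkyne carbon leads to the same product. Protodesilylation with AgF then gives the E-alkene, which is 33 itself. This path replaces steps 18 and 19.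

**Step 3.** Boron may transfer incompletely to pinacol, or, once the diol is free, enolisation at C6 may be followed by loss of the C5 oxygen (elimination back to an achiral dienone) or by retro-aldol ring opening rather than by ring closure. Fallback, setting out from 7: the two events are separated and the closure is made base-free. Boron is exchanged onto pinacol without base, bromohydrin diol 8 is isolated by rapid chromatography, and the C6–Br bond is ionised with Ag2O in MeCN so that the C5 hydroxyl closes the epoxide without an enolate being formed; the product is 9. This fallback makes no new compound (F0).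

## Further compounds

F1 | step 2 | (3aS,4R,7aR)-4,6-dibromo-2-(propan-2-yl)-7a-[(triisopropylsilyl)ethynyl]-3a,7a-dihydro-1,3-benzodioxol-5(4H)-one (acetal carbon unassigned) | BrC1=C[C@@](OC(C(C)C)O2)(C#C[Si](C(C)C)(C(C)C)C(C)C)[C@H]2[C@@H](Br)C1=O
F2 | step 16 | (1S,5R,6R)-3-[(diphenylmethylidene)amino]-5-hydroxy-5-[(triisopropylsilyl)ethynyl]-7-oxabicyclo[4.1.0]hept-3-en-2-one | C(=NC1=C[C@@](O)(C#C[Si](C(C)C)(C(C)C)C(C)C)[C@@H]2O[C@@H]2C1=O)(c1ccccc1)c1ccccc1
F3 | step 16 | (1S,5R,6R)-3-amino-5-hydroxy-5-[(triisopropylsilyl)ethynyl]-7-oxabicyclo[4.1.0]hept-3-en-2-one | NC1=C[C@@](O)(C#C[Si](C(C)C)(C(C)C)C(C)C)[C@@H]2O[C@@H]2C1=O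
F4 | step 16 | (2E,4E,6R)-4,6-dimethyldeca-2,4-dienoic acid | CCCC[C@@H](C)/C=C(C)/C=C/C(O)=O
F5 | step 16 | (2E,4E,6R)-4,6-dimethyldeca-2,4-dienoyl chloride | CCCC[C@@H](C)/C=C(C)/C=C/C(Cl)=O
F6 | step 18 | (2E,4E,6R)-N-[(1S,5R,6R)-5-hydroxy-5-[(3E,5E)-7-[(2-hydroxy-5-oxocyclopent-1-en-1-yl)amino]-7-oxohepta-3,5-dien-1-yn-1-yl]-2-oxo-7-oxabicyclo[4.1.0]hept-3-en-3-yl]-4,6-dimethyldeca-2,4-dienamide | CCCC[C@@H](C)/C=C(C)/C=C/C(=O)NC1=C[C@@](O)(C#C/C=C/C=C/C(=O)NC2=C(O)CCC2=O)[C@@H]2O[C@@H]2C1=O
F7 | step 18 | (2E,4E,6R)-N-[(1S,5R,6R)-5-hydroxy-5-[(1Z,3E,5E)-7-[(2-hydroxy-5-oxocyclopent-1-en-1-yl)amino]-7-oxo-2-(triethoxysilyl)hepta-1,3,5-trien-1-yl]-2-oxo-7-oxabicyclo[4.1.0]hept-3-en-3-yl]-4,6-dimethyldeca-2,4-dienamide | CCCC[C@@H](C)/C=C(C)/C=C/C(=O)NC1=C[C@@](O)(/C=C(\[Si](OCC)(OCC)OCC)/C=C/C=C/C(=O)NC2=C(O)CCC2=O)[C@@H]2O[C@@H]2C1=O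
F0 | step 3 | none | none
A1 | alternative 1 | benzoic acid | OC(=O)c1ccccc1
A2 | alternative 1 | (1S,2R)-1,2-dihydroxycyclohexa-3,5-diene-1-carboxylic acid | C1=C[C@@](O)(C(O)=O)[C@H](O)C=C1
A3 | alternative 2 | 1-[(2S,3R)-3-(3-hydroxypenta-1,4-dien-3-yl)oxiran-2-yl]prop-2-en-1-one | C=CC(O)(C=C)[C@@H]1O[C@@H]1C(=O)C=C
A4 | alternative 2 | (1S,5S,6R)-5-ethenyl-5-hydroxy-7-oxabicyclo[4.1.0]hept-3-en-2-one | C1=C[C@@](O)(C=C)[C@@H]2O[C@@H]2C1=O
A5 | alternative 3 | (S)-tert-butyl(dimethyl){[4-[(trimethylsilyl)ethynyl]cyclohexa-2,4-dien-1-yl]oxy}silane | C1[C@H](O[Si](C)(C)C(C)(C)C)C=CC(C#C[Si](C)(C)C)=C1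
A6 | alternative 3 | 7-(tert-butyldimethylsilyloxy)-5-[(trimethylsilyl)ethynyl]-2,3-dioxabicyclo[2.2.2]oct-5-ene, peroxide bridge anti to the silyloxy group | C1[C@@H]2OO[C@@H](C=C2C#C[Si](C)(C)C)[C@H]1O[Si](C)(C)C(C)(C)C
A7 | alternative 3 | tert-butyldimethylsilyl ether of syn-3,4:5,6-diepoxy-4-[(trimethylsilyl)ethynyl]cyclohexan-1-ol, both epoxides anti to the silyloxy group | C1[C@@H]2O[C@]2(C#C[Si](C)(C)C)[C@@H]3O[C@@H]3[C@H]1O[Si](C)(C)C(C)(C)C
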